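**Retrosynthetic overview**
The C15 caffeate ester is cut last (Steglich esterification, then global fluoride desilylation), and the C8(17) methylene is traced back to a C8 ketone.
The key disconnection cuts the C10–C20 and C9–C11 bonds: Me2CuLi adds to a C8-keto C9=C10 enone and the C8–C9 enolate is alkylated in the same flask by a C11–C15 iodide that carries C13.
The strategy rests on ring B (C5–C10): its C8 methylene, lying between C9 and the quaternary C10, is read as a C8 ketone with a C9=C10 double bond, which is the anisole ring of a 6-methoxytetralin whose benzylic quaternary carbon is C4 (set by asymmetric hydrovinylation).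
No ring is built: ring A and the aromatic ring B are bought together as 6-methoxy-1-tetralone and ring B is dearomatised by Birch reduction. A dienone with C5=C6 and C9=C10 double bonds would only be the keto tautomer of a phenol, so H-5 is delivered instead by ester-directed hydrogenation of the Birch C5=C10 alkene, and the C9=C10 enone is then restored by Saegusa–Ito oxidation.

Key step: step 13

Remark on the chemistry: labdane numbering is used for the decalin (C4 = quaternary carbon with the C18 methyl and the C19 carboxyl, C5 and C10 = ring fusion, C8 carries C17, C9 carries the C11–C15 chain with C16 on C13, C20 = methyl on C10). The target is taken exactly as drawn, (4S,5S,9R,10R,13S), with H-5, C20 and C19 mutually cis and the C9 chain trans to C20.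

**Route**

Step 1
Reactants: 1 6-methoxy-1-tetralone
Product: 2 6-methoxy-1-methylene-1,2,3,4-tetrahydronaphthalene
Conditions: Ph3PCH3Br, KOt-Bu, THF, 0 °C to rt
Reagents that add atoms: methyltriphenylphosphonium bromide, C[P+](c1ccccc1)(c1ccccc1)c1ccccc1.[Br-]
Why: Wittig methylenation of an aryl ketone is routine, and the acid-sensitive exocyclic styrene is carried on without storage so that the double bond does not move into the ring.

Step 2
Reactants: 2 6-methoxy-1-methylene-1,2,3,4-tetrahydronaphthalene
Product: 3 (R)-6-methoxy-1-methyl-1-vinyl-1,2,3,4-tetrahydronaphthalene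
Conditions: ethylene (1 atm), [Ni(allyl)Br]2 (cat.), BINOL-derived phosphoramidite with a bis(1-phenylethyl)amino group (cat.), NaB[3,5-(CF3)2C6H3]4 (cat.), CH2Cl2, −70 °C
Reagents that add atoms: ethylene, C=C
Why: Nickel-catalysed asymmetric hydrovinylation of 1-methylenetetralins is a known way to a benzylic all-carbon quaternary centre (the cationic nickel hydride adds to the styrene, ethylene inserts and β-hydride elimination frees the vinyl group), and the ligand enantiomer is chosen so that C4 comes out R here, which is S once the vinyl group has become the carboxyl.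

Step 3
Reactants: 3 (R)-6-methoxy-1-methyl-1-vinyl-1,2,3,4-tetrahydronaphthalene
Product: 4 (S)-6-methoxy-1-methyl-1,2,3,4-tetrahydronaphthalene-1-carbaldehyde
Conditions: O3, CH2Cl2/MeOH, −78 °C, Sudan Red 7B end-point; then Me2S, −78 °C to rt
Reagents that add atoms: ozone, [O-][O+]=O
Why: Ozonolysis with a dye end-point and reductive work-up cleaves the terminal vinyl group much faster than the anisole ring, and C4 has no α-hydrogen to epimerise.

Step 4
Reactants: 4 (S)-6-methoxy-1-methyl-1,2,3,4-tetrahydronaphthalene-1-carbaldehyde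
Product: 5 (S)-6-methoxy-1-methyl-1,2,3,4-tetrahydronaphthalene-1-carboxylic acid
Conditions: NaClO2, NaH2PO4, 2-methyl-2-butene, t-BuOH/H2O, rt
Reagents that add atoms: sodium chlorite, [Na+].[O-]Cl=O
Why: Pinnick oxidation copes with the hindered α-quaternary aldehyde, and the excess alkene scavenger for hypochlorous acid keeps the electron-rich ring from being chlorinated.

Step 5
Reactants: 5 (S)-6-methoxy-1-methyl-1,2,3,4-tetrahydronaphthalene-1-carboxylic acid
Product: 7 (S)-1-methyl-6-oxo-1,2,3,4,5,6,7,8-octahydronaphthalene-1-carboxylic acid, via Birch diene acid 6 (not isolated)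
Conditions: Li, NH3 (l), THF, t-BuOH, −78 to −33 °C; NH4Cl; then oxalic acid, MeOH/H2O, rt
Reagents that add atoms: water, O
Why: Birch reduction of the anisole ring, run on the lithium carboxylate so that C19 is not reduced, gives the 1,4-diene with the enol ether at C7=C8 and the tetrasubstituted C5=C10 alkene, and oxalic acid hydrolyses only the enol ether to the C8 ketone without moving the double bond into conjugation.

Step 6
Reactants: 7 (S)-1-methyl-6-oxo-1,2,3,4,5,6,7,8-octahydronaphthalene-1-carboxylic acid
Product: 8 2-(trimethylsilyl)ethyl (S)-1-methyl-6-oxo-1,2,3,4,5,6,7,8-octahydronaphthalene-1-carboxylate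
Conditions: Me3SiCH2CH2OH, PPh3, DIAD, THF, 0 °C to rt
Reagents that add atoms: 2-(trimethylsilyl)ethanol, C[Si](C)(C)CCO
Why: Mitsunobu esterification activates the primary alcohol and uses the hindered carboxylate as the nucleophile under near-neutral conditions that leave the β,γ-unsaturated ketone unconjugated, and this ester is later cleaved at silicon, so the hindrance at C19 will not matter.

Step 7
Reactants: 8 2-(trimethylsilyl)ethyl (S)-1-methyl-6-oxo-1,2,3,4,5,6,7,8-octahydronaphthalene-1-carboxylate
Product: 9 2-(trimethylsilyl)ethyl (1S,4aR,8aS)-1-methyl-6-oxodecahydronaphthalene-1-carboxylate (cis-fused, H-5 and H-10 on the face of the C19 ester)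
Conditions: H2 (10 bar), [Ir(cod)(PCy3)(py)]B[3,5-(CF3)2C6H3]4 (cat.), CH2Cl2, rt
Reagents that add atoms: none
Why: In this carbonyl-directed hydrogenation the cationic iridium catalyst is held by the C19 ester carbonyl and delivers both hydrogens to the C5=C10 alkene from the ester face, which sets H-5 cis to C19 (the hydrogen on C10 is removed again in step 8).

Step 8
Reactants: 9 2-(trimethylsilyl)ethyl (1S,4aR,8aS)-1-methyl-6-oxodecahydronaphthalene-1-carboxylate
Product: 11 2-(trimethylsilyl)ethyl (1S,8aS)-1-methyl-6-oxo-1,2,3,4,6,7,8,8a-octahydronaphthalene-1-carboxylate, via trimethylsilyl enol ether 10 (not isolated)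
Conditions: TMSOTf, Et3N, CH2Cl2, 0 °C to rt (equilibrating); then Pd(OAc)2 (1.05 equiv), MeCN, rt
Reagents that add atoms: none
Why: In this Saegusa–Ito oxidation a cis-fused 2-decalone is expected to enolise toward the ring fusion under equilibrating silylation (C8=C9 enol ether), and stoichiometric divalent palladium then removes H-10 to give the C9=C10 enone; with only one equivalent of enol ether the enone cannot be dehydrogenated further to the phenol, and H-5 is untouched.

Step 9
Reactants: 12 (R)-methyl hydrogen 3-methylglutarate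
Product: 13 methyl (R)-5-hydroxy-3-methylpentanoate
Conditions: BH3·SMe2, THF, −10 °C to rt; then H2O
Reagents that add atoms: none
Why: Borane reduces the free carboxylic acid much faster than the methyl ester, which keeps the two arms at the future C13 distinct, and the hydroxy ester is silylated at once so that it cannot lactonise.

Step 10
Reactants: 13 methyl (R)-5-hydroxy-3-methylpentanoate
Product: 14 methyl (R)-5-(tert-butyldimethylsilyloxy)-3-methylpentanoate
Conditions: TBSCl, imidazole, DMF, 0 °C to rt
Reagents that add atoms: tert-butyldimethylsilyl chloride, CC(C)(C)[Si](C)(C)Cl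
Why: Standard silylation of a primary alcohol masks the future C15 oxygen, and the stereocentre is remote.

Step 11
Reactants: 14 methyl (R)-5-(tert-butyldimethylsilyloxy)-3-methylpentanoate
Product: 15 (S)-5-(tert-butyldimethylsilyloxy)-3-methylpentan-1-ol
Conditions: LiBH4, THF, 0 °C to rt
Reagents that add atoms: none
Why: LiBH4 reduces the methyl ester to the primary alcohol and leaves the silyl ether alone; the descriptor changes only because the priorities of the two arms change.

Step 12
Reactants: 15 (S)-5-(tert-butyldimethylsilyloxy)-3-methylpentan-1-ol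
Product: 16 (R)-tert-butyl[(5-iodo-3-methylpentyl)oxy]dimethylsilane
Conditions: I2, PPh3, imidazole, CH2Cl2, 0 °C
Reagents that add atoms: iodine, II
Why: Appel-type iodination of the primary alcohol under buffered conditions gives the C11 iodide without loss of the silyl ether.

Step 13
Reactants: 11 2-(trimethylsilyl)ethyl (1S,8aS)-1-methyl-6-oxo-1,2,3,4,6,7,8,8a-octahydronaphthalene-1-carboxylate; 16 (R)-tert-butyl[(5-iodo-3-methylpentyl)oxy]dimethylsilane
Product: 19 2-(trimethylsilyl)ethyl 15-(tert-butyldimethylsilyloxy)-8-oxo-17-norlabdan-19-oate (H-5, C20 and C19 cis; C9 chain trans to C20; 13S), via lithium C8–C9 enolate 17 (not isolated), via C9-epimeric ketone 18 (not isolated)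
Conditions: MeLi (2 equiv), CuI, Et2O, 0 °C; 11, −20 to 0 °C; then 16, THF/HMPA, −20 °C to rt; aq NH4Cl/NH3; crude product, NaOMe (cat.), MeOH/THF, rt
Reagents that add atoms: methyllithium, [Li]C
Why: Me2CuLi forms a π-complex with the enone and transfers methyl to the β-carbon C10 through a trivalent copper intermediate (C10–C20 bond), leaving lithium enolate 17 across C8–C9, which in THF/HMPA displaces iodide from the primary iodide 16 (C9–C11 bond). The closest known reaction type is the conjugate addition of Me2CuLi to 4,4a,5,6,7,8-hexahydro-2(3H)-naphthalenones, which gives cis-fused angular-methyl decalones, combined with alkyl halide trapping of the regiospecific enolate; no ring is closed, since both rings are already present. C10 is controlled by the substrate: in 11 H-5 is axial on ring A and the C18 methyl on C4 is axial on the opposite face, 1,3 to C10, so methyl should enter from the face of H-5 and of the C19 ester and make the ring fusion cis. At C9 the iodide should approach the cis-fused enolate from its convex face (the face of C20), which gives the axial chain of 18. Because C9 is still α to the ketone, the methoxide treatment re-protonates the C8–C9 enolate from that same convex face and should settle the chain equatorial and trans to C20 as in 19, while C13 arrives unchanged with 16. The step needs 1,4- over 1,2-addition (soft cuprate, hindered ester untouched), alkylation at C9 and not at C7 (the enolate is generated regiospecifically and is trapped with excess iodide in HMPA before proton exchange) and C- over O-alkylation (iodide as leaving group).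

Step 14
Reactants: 19 2-(trimethylsilyl)ethyl 15-(tert-butyldimethylsilyloxy)-8-oxo-17-norlabdan-19-oate
Product: 20 2-(trimethylsilyl)ethyl 15-(tert-butyldimethylsilyloxy)labd-8(17)-en-19-oate (configuration as in 19)
Conditions: Zn, CH2Br2, TiCl4, THF/CH2Cl2, 0 °C to rt
Reagents that add atoms: dibromomethane, BrCBr
Why: The Takai–Lombardo methylenation uses a non-basic zinc–titanium methylene reagent that olefinates hindered, enolisable ketones without epimerising the α-centre, so the C9 configuration from step 13 is carried into the 8(17)-alkene while the hindered ester and the silyl ether stay intact.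

Step 15
Reactants: 20 2-(trimethylsilyl)ethyl 15-(tert-butyldimethylsilyloxy)labd-8(17)-en-19-oate
Product: 21 2-(trimethylsilyl)ethyl 15-hydroxylabd-8(17)-en-19-oate
Conditions: PPTS, MeOH, rt to 40 °C
Reagents that add atoms: none
Why: Mild acid-catalysed methanolysis removes the primary TBS ether and is too weak to move the exocyclic alkene into the ring or to touch the 2-(trimethylsilyl)ethyl ester.

Step 16
Reactants: 22 (E)-caffeic acid
Product: 24 (E)-3,4-bis(tert-butyldimethylsilyloxy)cinnamic acid, via tris-silylated caffeate 23 (not isolated)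
Conditions: TBSCl (3.3 equiv), imidazole, DMF, rt; then AcOH/THF/H2O, rt
Reagents that add atoms: tert-butyldimethylsilyl chloride, CC(C)(C)[Si](C)(C)Cl
Why: Exhaustive silylation is followed by selective hydrolysis of the silyl ester, which is far more labile to mild aqueous acid than the two aryl silyl ethers, and the E alkene is unaffected.

Step 17
Reactants: 21 2-(trimethylsilyl)ethyl 15-hydroxylabd-8(17)-en-19-oate; 24 (E)-3,4-bis(tert-butyldimethylsilyloxy)cinnamic acid
Product: 25 2-(trimethylsilyl)ethyl 15-[(E)-3,4-bis(tert-butyldimethylsilyloxy)cinnamoyloxy]labd-8(17)-en-19-oate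
Conditions: EDC·HCl, DMAP, CH2Cl2, 0 °C to rt
Reagents that add atoms: none
Why: Steglich esterification acylates the unhindered primary C15 alcohol under conditions that neither isomerise the cinnamate nor disturb the silyl groups.

Step 18
Reactants: 25 2-(trimethylsilyl)ethyl 15-[(E)-3,4-bis(tert-butyldimethylsilyloxy)cinnamoyloxy]labd-8(17)-en-19-oate
Product: 26 (4S,5S,9R,10R,13S)-15-[(E)-3-(3,4-dihydroxyphenyl)prop-2-enoyloxy]labd-8(17)-en-19-oic acid (target CNP0130717.2)
Conditions: TBAF, AcOH, THF, 0 °C to rt, under argon
Reagents that add atoms: none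
Why: In this fluoride desilylation the two aryl silyl ethers are cleaved at silicon and the 2-(trimethylsilyl)ethyl ester fragments to fluorotrimethylsilane, ethylene and the C19 carboxylate regardless of the hindrance at C19, while acetic acid buffering and exclusion of air protect the caffeate ester and the catechol.

**Compound list**
1 | 6-methoxy-1-tetralone | COc1ccc2c(c1)CCCC2=O | starting material
2 | 6-methoxy-1-methylene-1,2,3,4-tetrahydronaphthalene | COc1ccc2c(c1)CCCC2=C | intermediate
3 | (R)-6-methoxy-1-methyl-1-vinyl-1,2,3,4-tetrahydronaphthalene | COc1ccc2c(c1)CCC[C@]2(C)C=C | intermediate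
4 | (S)-6-methoxy-1-methyl-1,2,3,4-tetrahydronaphthalene-1-carbaldehyde | COc1ccc2c(c1)CCC[C@]2(C)C=O | intermediate
5 | (S)-6-methoxy-1-methyl-1,2,3,4-tetrahydronaphthalene-1-carboxylic acid | COc1ccc2c(c1)CCC[C@]2(C)C(=O)O | intermediate
6 | (S)-6-methoxy-1-methyl-1,2,3,4,5,8-hexahydronaphthalene-1-carboxylic acid (Birch diene acid) | COC1=CCC2=C(C1)CCC[C@]2(C)C(=O)O | intermediate
7 | (S)-1-methyl-6-oxo-1,2,3,4,5,6,7,8-octahydronaphthalene-1-carboxylic acid (C8 ketone, C5=C10 alkene) | O=C1CCC2=C(C1)CCC[C@]2(C)C(=O)O | intermediate
8 | 2-(trimethylsilyl)ethyl (S)-1-methyl-6-oxo-1,2,3,4,5,6,7,8-octahydronaphthalene-1-carboxylate | O=C1CCC2=C(C1)CCC[C@]2(C)C(=O)OCC[Si](C)(C)C | intermediate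
9 | 2-(trimethylsilyl)ethyl (1S,4aR,8aS)-1-methyl-6-oxodecahydronaphthalene-1-carboxylate (cis-fused, H-5 and H-10 on the ester face) | O=C1CC[C@H]2[C@@H](C1)CCC[C@]2(C)C(=O)OCC[Si](C)(C)C | intermediate
10 | 2-(trimethylsilyl)ethyl 1-methyl-6-(trimethylsilyloxy)-1,2,3,4,4a,7,8,8a-octahydronaphthalene-1-carboxylate (C8=C9 enol ether of 9) | C[Si](C)(C)OC=1CC[C@H]2[C@@H](C=1)CCC[C@]2(C)C(=O)OCC[Si](C)(C)C | intermediate
11 | 2-(trimethylsilyl)ethyl (1S,8aS)-1-methyl-6-oxo-1,2,3,4,6,7,8,8a-octahydronaphthalene-1-carboxylate (C8 ketone, C9=C10 alkene, H-5 cis to C19) | O=C1CC[C@H]2C(=C1)CCC[C@]2(C)C(=O)OCC[Si](C)(C)C | intermediate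
12 | (R)-methyl hydrogen 3-methylglutarate | COC(=O)C[C@H](C)CC(=O)O | starting material
13 | methyl (R)-5-hydroxy-3-methylpentanoate | COC(=O)C[C@H](C)CCO | intermediate
14 | methyl (R)-5-(tert-butyldimethylsilyloxy)-3-methylpentanoate | COC(=O)C[C@H](C)CCO[Si](C)(C)C(C)(C)C | intermediate
15 | (S)-5-(tert-butyldimethylsilyloxy)-3-methylpentan-1-ol | OCC[C@H](C)CCO[Si](C)(C)C(C)(C)C | intermediate
16 | (R)-tert-butyl[(5-iodo-3-methylpentyl)oxy]dimethylsilane | ICC[C@H](C)CCO[Si](C)(C)C(C)(C)C | intermediate
17 | lithium C8–C9 enolate of the cis-fused 10-methyl decalone ester | [Li]OC=1CC[C@H]2[C@](C)(CCC[C@]2(C)C(=O)OCC[Si](C)(C)C)C=1 | intermediate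
18 | C9 epimer of 19 (chain cis to C20) | O=C1CC[C@H]2[C@](C)(CCC[C@]2(C)C(=O)OCC[Si](C)(C)C)[C@H]1CC[C@H](C)CCO[Si](C)(C)C(C)(C)C | intermediate
19 | 2-(trimethylsilyl)ethyl 15-(tert-butyldimethylsilyloxy)-8-oxo-17-norlabdan-19-oate (H-5, C20, C19 cis; C9 chain trans to C20; 13S) | O=C1CC[C@H]2[C@](C)(CCC[C@]2(C)C(=O)OCC[Si](C)(C)C)[C@@H]1CC[C@H](C)CCO[Si](C)(C)C(C)(C)C | intermediate
20 | 2-(trimethylsilyl)ethyl 15-(tert-butyldimethylsilyloxy)labd-8(17)-en-19-oate | C=C1CC[C@H]2[C@](C)(CCC[C@]2(C)C(=O)OCC[Si](C)(C)C)[C@@H]1CC[C@H](C)CCO[Si](C)(C)C(C)(C)C | intermediate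
21 | 2-(trimethylsilyl)ethyl 15-hydroxylabd-8(17)-en-19-oate | C=C1CC[C@H]2[C@](C)(CCC[C@]2(C)C(=O)OCC[Si](C)(C)C)[C@@H]1CC[C@H](C)CCO | intermediate
22 | (E)-caffeic acid | O=C(O)/C=C/c1ccc(O)c(O)c1 | starting material
23 | tert-butyldimethylsilyl (E)-3,4-bis(tert-butyldimethylsilyloxy)cinnamate | CC(C)(C)[Si](C)(C)OC(=O)/C=C/c1ccc(O[Si](C)(C)C(C)(C)C)c(O[Si](C)(C)C(C)(C)C)c1 | intermediate
24 | (E)-3,4-bis(tert-butyldimethylsilyloxy)cinnamic acid | O=C(O)/C=C/c1ccc(O[Si](C)(C)C(C)(C)C)c(O[Si](C)(C)C(C)(C)C)c1 | intermediate
25 | 2-(trimethylsilyl)ethyl 15-[(E)-3,4-bis(tert-butyldimethylsilyloxy)cinnamoyloxy]labd-8(17)-en-19-oate | C=C1CC[C@H]2[C@](C)(CCC[C@]2(C)C(=O)OCC[Si](C)(C)C)[C@@H]1CC[C@H](C)CCOC(=O)/C=C/c1ccc(O[Si](C)(C)C(C)(C)C)c(O[Si](C)(C)C(C)(C)C)c1 | intermediate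
26 | (4S,5S,9R,10R,13S)-15-[(E)-3-(3,4-dihydroxyphenyl)prop-2-enoyloxy]labd-8(17)-en-19-oic acid | C=C1CC[C@H]2[C@](C)(CCC[C@]2(C)C(=O)O)[C@@H]1CC[C@H](C)CCOC(=O)/C=C/c1ccc(O)c(O)c1 | target

**Step count**
Total: 18 steps. Longest linear sequence: 13 steps (steps 1–8, 13, 14, 15, 17, 18).

**Steps most likely to fail**

1. Step 13. The hindered, copper-containing enolate may be alkylated only slowly by the unactivated iodide, so that proton exchange, alkylation at C7 or simple protonation take over, and the C9 equilibrium may not lie far enough on the side of the equatorial chain. The fallback sets out from enone 11 and alcohol 15 and replaces the alkylation by an aldol condensation and reduction. Alcohol 15 is oxidised with Dess–Martin periodinane to (R)-5-(tert-butyldimethylsilyloxy)-3-methylpentanal F1. Enolate 17, made from 11 as before, is transmetallated with ZnCl2 and added to F1 to give the C9–C11 aldol adduct F2. This is converted with MsCl and Et3N into the C11 mesylate F3, and DBU eliminates it to the C9=C11 alkylidene ketone F4. Hydrogenation of F4 over palladium on carbon should deliver hydrogen to C9 from the convex face and give ketone 19, where the route resumes.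

2. Step 8. The equilibrating silylation may enolise the C8 ketone toward C7 as well as toward C9, which would lead to the C6=C7 enone beside 11. The fallback sets out from keto ester 8 and leaves out steps 7 and 8. Catalytic DBU in CH2Cl2 moves the C5=C10 double bond into conjugation, which can only give the C9=C10 enone, as a mixture of 11 and its C5 epimer, 2-(trimethylsilyl)ethyl (1S,8aR)-1-methyl-6-oxo-1,2,3,4,6,7,8,8a-octahydronaphthalene-1-carboxylate F5. The two diastereomers are separated by chromatography and F5 is returned to the same DBU equilibration. The route is rejoined at 11.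

3. Step 7. Turnover at the hindered tetrasubstituted alkene may be slow, and acid-type conjugation of the β,γ-unsaturated ketone by the iridium hydride may then compete and scramble C5. The fallback sets out from keto ester 8 and protects the ketone first. 1,2-Bis(trimethylsilyloxy)ethane with catalytic TMSOTf at −78 °C gives the C8 dioxolane with the C5=C10 alkene in place, F6. This is hydrogenated with the same iridium catalyst at higher pressure and longer time to the cis-fused dioxolane F7. PPTS in aqueous acetone then frees the ketone and returns the route to 9.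

**Further compounds**
F1 | step 13 | (R)-5-(tert-butyldimethylsilyloxy)-3-methylpentanal | O=CC[C@H](C)CCO[Si](C)(C)C(C)(C)C
F2 | step 13 | C9–C11 aldol adduct of enolate 17 and F1 (C9 and C11 as a mixture) | O=C1CC[C@H]2[C@](C)(CCC[C@]2(C)C(=O)OCC[Si](C)(C)C)C1C(O)C[C@H](C)CCO[Si](C)(C)C(C)(C)C
F3 | step 13 | C11 mesylate of F2 | O=C1CC[C@H]2[C@](C)(CCC[C@]2(C)C(=O)OCC[Si](C)(C)C)C1C(OS(C)(=O)=O)C[C@H](C)CCO[Si](C)(C)C(C)(C)C
F4 | step 13 | C9=C11 alkylidene ketone (alkene geometry not controlled, either isomer serves) | O=C1CC[C@H]2[C@](C)(CCC[C@]2(C)C(=O)OCC[Si](C)(C)C)C1=CC[C@H](C)CCO[Si](C)(C)C(C)(C)C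
F5 | step 8 | 2-(trimethylsilyl)ethyl (1S,8aR)-1-methyl-6-oxo-1,2,3,4,6,7,8,8a-octahydronaphthalene-1-carboxylate (C5 epimer of 11) | O=C1CC[C@@H]2C(=C1)CCC[C@]2(C)C(=O)OCC[Si](C)(C)C
F6 | step 7 | C8 ethylene ketal of 8 (C5=C10 alkene retained) | O1CCOC12CCC3=C(C2)CCC[C@]3(C)C(=O)OCC[Si](C)(C)C
F7 | step 7 | C8 ethylene ketal of 9 (cis-fused, H-5 and H-10 on the ester face) | O1CCOC12CC[C@H]3[C@@H](C2)CCC[C@]3(C)C(=O)OCC[Si](C)(C)C
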